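The core is cut at the ring-fusion nitrogen: its bond to the ring-fusion CH (piperidine/azepane junction) and the CH2–CH2 bond next to nitrogen in the azepane. One pot makes both: an N-(trimethylsilylmethyl) amine adds to a tethered α-alkylidene-β-methyl-butyrolactone (piperidine closure), then photoredox desilylation turns the N-CH2 carbon into a radical that joins the β-carbon of allyl acrylate, a union of two normally electrophilic carbons. The step exploits the β-amino carbonyl pattern N–CH–CH–C(OH) and the N–(CH2)3–C(OH) chain of the azepane. The precursor is an acyclic ammonium salt holding two chiral-pool stereocentres, which relay the other six. Dieckmann ring opening and a tetronate [4+1] annulation complete the rings.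

Key step: step 6

Remark: 5, 8 and 19 are assumed to be catalogue compounds (19 is otherwise one O-methylation from 3-methyltetronic acid).
Remark: 11 is drawn as the E isomer; the E/Z mixture converges in step 6.
Remark: hydroxy ketones 15 and 16 are drawn open-chain but equilibrate with cyclic hemiketals; the ester-bearing carbon of 15 and the butenolide C5 of 20 are not stereodefined.

Step 1
Reactants: 1 methyl (R)-2-hydroxybutanoate
Product: 2 methyl (R)-2-(benzyloxy)butanoate
Conditions: BnOC(=NH)CCl3 (1.3 equiv), TfOH (5 mol %), cyclohexane/CH2Cl2 2:1, 0 °C to rt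
Reagents that add atoms: benzyl 2,2,2-trichloroacetimidate, N=C(OCc1ccccc1)C(Cl)(Cl)Cl
Why: Acid-catalysed O-benzylation with a trichloroacetimidate needs no base, so the α-stereocentre of the hydroxy ester should survive.

Step 2
Reactants: 2 methyl (R)-2-(benzyloxy)butanoate
Product: 3 (R)-2-(benzyloxy)butanal
Conditions: iBu2AlH (1.1 equiv), CH2Cl2, −78 °C; aq. Rochelle salt
Reagents that add atoms: none
Why: Partial iBu2AlH reduction of an ester stops at the aldehyde because the tetrahedral aluminium acetal is stable at −78 °C, and the crude α-alkoxy aldehyde is used at once to avoid racemisation.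

Step 3
Reactants: 3 (R)-2-(benzyloxy)butanal; 4 (trimethylsilyl)methanamine; 5 pent-4-en-1-ylmagnesium bromide
Product: 7 (3R,4R)-3-(benzyloxy)-N-[(trimethylsilyl)methyl]non-8-en-4-amine, via aldimine 6 (not isolated)
Conditions: 4 (1.05 equiv), MgSO4, CH2Cl2, 0 °C; filter, concentrate; then 5 (2 equiv), Et2O, −78 to −20 °C
Reagents that add atoms: none
Why: Imine condensation followed by a chelation-controlled Grignard addition, in which magnesium bridges the imine nitrogen and the benzyloxy oxygen in a five-membered chelate and the nucleophile enters anti to the ethyl group, should give the 3,4-syn (3R,4R) amino ether.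

Step 4
Reactants: 8 (S)-4-methyloxolan-2-one
Product: 10 (S)-4-methyl-3-methylideneoxolan-2-one, via formyl enolate 9 (not isolated)
Conditions: NaH (1.2 equiv), HCO2Et (1.5 equiv), Et2O, 0 °C to rt; then (CH2O)n (5 equiv), THF, reflux
Reagents that add atoms: paraformaldehyde (as formaldehyde), C=O
Why: α-Methylenation by Claisen formylation and formaldehyde aldol/deformylation, in which the formyl enolate 9 adds to formaldehyde and the formyl group leaves as formate, never enolises the β-stereocentre.

Step 5
Reactants: 7 (3R,4R)-3-(benzyloxy)-N-[(trimethylsilyl)methyl]non-8-en-4-amine; 10 (S)-4-methyl-3-methylideneoxolan-2-one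
Product: 11 (3R,4R)-3-(benzyloxy)-8-[(4S)-4-methyl-2-oxooxolan-3-ylidene]-N-[(trimethylsilyl)methyl]octan-4-aminium p-toluenesulfonate
Conditions: 7 as its salt with TsOH·H2O (1.05 equiv), 10 (3 equiv), second-generation Hoveyda–Grubbs catalyst RuCl2(SIMes)(=CH-C6H4-2-OiPr) (5 mol %), 2,6-dichloro-1,4-benzoquinone (10 mol %), CH2Cl2, 40 °C; trituration with Et2O
Reagents that add atoms: p-toluenesulfonic acid monohydrate, Cc1ccc(cc1)S(=O)(=O)O.O
Why: Olefin cross metathesis of a terminal alkene with an α-methylene lactone should work because the ammonium salt spares the ruthenium carbene and blocks early conjugate addition, the benzoquinone suppresses double-bond migration, and the E/Z ratio is irrelevant.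

Step 6
Reactants: 11 alkylidene lactone ammonium p-toluenesulfonate; 12 allyl acrylate
Product: 14 allyl 4-[(2S,6R)-2-[(3R,4S)-4-methyl-2-oxooxolan-3-yl]-6-[(1R)-1-(benzyloxy)propyl]piperidin-1-yl]butanoate, via silylmethyl piperidine 13 (not isolated)
Conditions: K2HPO4 (2 equiv), MeCN/MeOH 4:1 (0.02 M), 50 °C, dark; then 12 (3 equiv), [Ir(ppy)2(dtbbpy)]PF6 (1 mol %), degassed, blue LEDs (450 nm), 25 °C
Reagents that add atoms: none
Why: Neutralisation frees the secondary amine, which adds reversibly to the β-carbon of the alkylidene lactone (aza-Michael, N–CH bond); the photoexcited trivalent iridium complex then oxidises the tertiary α-silylamine 13, methanol removes silicon from the radical cation, and the nucleophilic N-CH2 radical adds to the β-carbon of allyl acrylate (CH2–CH2 bond) before the α-ester radical is reduced by divalent iridium and protonated. The closest known reactions are the intramolecular aza-Michael route to 2,6-disubstituted piperidines and the photoredox Giese addition of α-silylamines to acrylates. Only the piperidine ring closes, in the 6-exo-trig mode. The ring-fusion CH should be set under thermodynamic control by the existing aminomethine carbon (2,6-cis, both substituents equatorial), and the lactone α-carbon should equilibrate through retro-Michael/Michael addition to the arrangement trans to the neighbouring methyl group, so each new centre is read from a different chiral-pool centre. The step needs radical formation at the N-CH2 carbon only, which the silicon atom secures, and it needs the amine to be tertiary before the acrylate arrives, which the order of addition secures.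

Step 7
Reactants: 14 piperidine lactone allyl ester
Product: 15 allyl (4R,10R,10aS)-4-[(1R)-1-(benzyloxy)propyl]-10-[(2S)-1-hydroxypropan-2-yl]-9-oxodecahydropyrido[1,2-a]azepine-8-carboxylate
Conditions: KOtBu (2.5 equiv), THF, 0 °C to rt; AcOH quench
Reagents that add atoms: none
Why: Dieckmann condensation with the lactone carbonyl as acceptor closes the seven-membered ring (7-exo-trig) with the lactone oxygen leaving as the primary alkoxide, and the β-keto ester enolate both drives the equilibrium and keeps the neighbouring ring stereocentre from enolising.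

Step 8
Reactants: 15 β-keto allyl ester
Product: 16 (4R,10R,10aS)-4-[(1R)-1-(benzyloxy)propyl]-10-[(2S)-1-hydroxypropan-2-yl]perhydropyrido[1,2-a]azepin-9-one
Conditions: Pd(PPh3)4 (5 mol %), morpholine (2 equiv), THF, rt
Reagents that add atoms: none
Why: Tsuji deallylation–decarboxylation, in which zerovalent palladium ionises the allyl ester and morpholine traps the allyl group, lets the β-keto acid lose CO2 at room temperature under neutral conditions, so the ketone α-stereocentre sees neither acid nor strong base.

Step 9
Reactants: 16 hydroxy ketone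
Product: 17 (2S)-2-[(4R,10R,10aS)-4-[(1R)-1-(benzyloxy)propyl]-9-oxoperhydropyrido[1,2-a]azepin-10-yl]propanoic acid
Conditions: TEMPO (10 mol %), NaClO2 (2 equiv), NaOCl (2 mol %), MeCN/NaH2PO4–Na2HPO4 buffer pH 6.7, 35 °C
Reagents that add atoms: sodium chlorite, [Na+].[O-]Cl=O
Why: TEMPO/chlorite oxidation takes the primary alcohol (open form of the hemiketal) through the aldehyde to the acid, while the amine is protonated at pH 6.7 and so protected from oxidation.

Step 10
Reactants: 17 keto acid
Product: 18 (2S)-2-[(4R,10R,10aS)-4-[(1R)-1-(benzyloxy)propyl]-9-oxoperhydropyrido[1,2-a]azepin-10-yl]-N-methoxy-N-methylpropanamide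
Conditions: 1,1'-carbonyldiimidazole (1.2 equiv), CH2Cl2, rt; then MeNH(OMe)·HCl (1.5 equiv), rt
Reagents that add atoms: N,O-dimethylhydroxylamine hydrochloride, CNOC.Cl
Why: Weinreb amide formation through the acyl imidazole runs near neutrality and gives an acyl group that later accepts exactly one carbanion.

Step 11
Reactants: 18 keto Weinreb amide; 19 4-methoxy-3-methylfuran-2(5H)-one
Product: 21 spiro cyclopentanone with free tertiary hydroxyl (benzyl ether; all stereocentres as in 23), via lithium alkoxide 20 (not isolated)
Conditions: 19 (1.5 equiv), LiN(iPr)2 (1.45 equiv), THF, −78 °C; add 18; then LiN(iPr)2 (1.6 equiv), −78 to −20 °C; AcOH, −78 °C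
Reagents that add atoms: none
Why: In this [4+1] annulation by vinylogous aldol addition and intramolecular Weinreb acylation, the C5 anion of 19 should add to the azepanone carbonyl opposite the α-branch (trans carbinol 20), a second deprotonation at C5 gives an alkoxide–furanolate dianion in which lithium bridging holds the carbinol oxygen syn to the ring oxygen while C5 acylates on the amide (5-exo-trig) and sets the spiro centre, and the chelated tetrahedral adduct releases the ketone only on acidic work-up so that retro-aldol cleavage is avoided.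

Step 12
Reactants: 21 spiro cyclopentanone
Product: 22 O-benzyl ether of the target (side-chain hydroxyl benzylated)
Conditions: Me4NBH(OAc)3 (5 equiv), MeCN/AcOH 1:1, −20 °C
Reagents that add atoms: none
Why: In this Evans–Saksena hydroxyl-directed reduction the tertiary hydroxyl binds the acetoxyborohydride and delivers hydride to the ketone face it occupies, which should give the 1,3-anti diol with the new hydroxyl cis to the neighbouring methyl group, and the acidic medium suppresses retro-aldol cleavage.

Step 13
Reactants: 22 O-benzyl ether of the target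
Product: 23 CNP0267781.1
Conditions: H2 (1 atm), Pd(OH)2/C (20 wt %), MeOH, AcOH (2 equiv), rt
Reagents that add atoms: none
Why: Hydrogenolysis of the benzyl ether over Pd(OH)2/C should leave the tetrasubstituted alkoxy-butenolide alkene untouched, and acetic acid keeps the amine from poisoning the catalyst.

Compound list
1 | methyl (R)-2-hydroxybutanoate | CC[C@@H](O)C(=O)OC | starting material
2 | methyl (R)-2-(benzyloxy)butanoate | CC[C@@H](OCc1ccccc1)C(=O)OC | intermediate
3 | (R)-2-(benzyloxy)butanal | CC[C@@H](OCc1ccccc1)C=O | intermediate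
4 | (trimethylsilyl)methanamine | C[Si](C)(C)CN | starting material
5 | pent-4-en-1-ylmagnesium bromide (THF solution) | C=CCCC[Mg]Br | starting material
6 | (R,E)-N-[2-(benzyloxy)butylidene]-1-(trimethylsilyl)methanamine | CC[C@@H](OCc1ccccc1)/C=N/C[Si](C)(C)C | intermediate
7 | (3R,4R)-3-(benzyloxy)-N-[(trimethylsilyl)methyl]non-8-en-4-amine | CC[C@@H](OCc1ccccc1)[C@H](NC[Si](C)(C)C)CCCC=C | intermediate
8 | (S)-4-methyloxolan-2-one [(S)-β-methyl-γ-butyrolactone] | C[C@H]1CC(=O)OC1 | starting material
9 | sodium [(4S)-4-methyl-2-oxooxolan-3-ylidene]methanolate | C[C@H]1C(=C[O-])C(=O)OC1.[Na+] | intermediate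
10 | (S)-4-methyl-3-methylideneoxolan-2-one | C[C@H]1C(=C)C(=O)OC1 | intermediate
11 | (3R,4R)-3-(benzyloxy)-8-[(4S)-4-methyl-2-oxooxolan-3-ylidene]-N-[(trimethylsilyl)methyl]octan-4-aminium p-toluenesulfonate (E drawn) | CC[C@@H](OCc1ccccc1)[C@H]([NH2+]C[Si](C)(C)C)CCC/C=C1\[C@H](C)COC1=O.Cc1ccc(cc1)S(=O)(=O)[O-] | intermediate
12 | prop-2-en-1-yl prop-2-enoate (allyl acrylate) | C=CC(=O)OCC=C | starting material
13 | (3R,4S)-3-[(2S,6R)-6-[(1R)-1-(benzyloxy)propyl]-1-[(trimethylsilyl)methyl]piperidin-2-yl]-4-methyloxolan-2-one (2,6-cis piperidine, trans lactone) | CC[C@@H](OCc1ccccc1)[C@H]1CCC[C@@H]([C@H]2[C@H](C)COC2=O)N1C[Si](C)(C)C | intermediate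
14 | allyl 4-[(2S,6R)-2-[(3R,4S)-4-methyl-2-oxooxolan-3-yl]-6-[(1R)-1-(benzyloxy)propyl]piperidin-1-yl]butanoate | CC[C@@H](OCc1ccccc1)[C@H]1CCC[C@@H]([C@H]2[C@H](C)COC2=O)N1CCCC(=O)OCC=C | intermediate
15 | allyl (4R,10R,10aS)-4-[(1R)-1-(benzyloxy)propyl]-10-[(2S)-1-hydroxypropan-2-yl]-9-oxodecahydropyrido[1,2-a]azepine-8-carboxylate | CC[C@@H](OCc1ccccc1)[C@H]1CCC[C@H]2[C@@H]([C@H](C)CO)C(=O)C(C(=O)OCC=C)CCN12 | intermediate
16 | (4R,10R,10aS)-4-[(1R)-1-(benzyloxy)propyl]-10-[(2S)-1-hydroxypropan-2-yl]perhydropyrido[1,2-a]azepin-9-one | CC[C@@H](OCc1ccccc1)[C@H]1CCC[C@H]2[C@@H]([C@H](C)CO)C(=O)CCCN12 | intermediate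
17 | (2S)-2-[(4R,10R,10aS)-4-[(1R)-1-(benzyloxy)propyl]-9-oxoperhydropyrido[1,2-a]azepin-10-yl]propanoic acid | CC[C@@H](OCc1ccccc1)[C@H]1CCC[C@H]2[C@@H]([C@H](C)C(=O)O)C(=O)CCCN12 | intermediate
18 | (2S)-2-[(4R,10R,10aS)-4-[(1R)-1-(benzyloxy)propyl]-9-oxoperhydropyrido[1,2-a]azepin-10-yl]-N-methoxy-N-methylpropanamide | CC[C@@H](OCc1ccccc1)[C@H]1CCC[C@H]2[C@@H]([C@H](C)C(=O)N(C)OC)C(=O)CCCN12 | intermediate
19 | 4-methoxy-3-methylfuran-2(5H)-one | COC1=C(C)C(=O)OC1 | starting material
20 | lithium alkoxide of the ketone adduct: azepane carbinol carbon bearing the butenolide C5 trans to the amide side chain (C5 epimers) | CC[C@@H](OCc1ccccc1)[C@H]1CCC[C@H]2[C@@H]([C@H](C)C(=O)N(C)OC)[C@]([O-])(C3OC(=O)C(C)=C3OC)CCCN12.[Li+] | intermediate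
21 | spiro cyclopentanone: the carbinol carbon of 23 next to the spiro centre is a ketone, side-chain hydroxyl benzylated, other stereocentres as in 23 | CC[C@@H](OCc1ccccc1)[C@H]1CCC[C@H]2[C@H]3[C@H](C)C(=O)[C@@]4(OC(=O)C(C)=C4OC)[C@]3(O)CCCN12 | intermediate
22 | O-benzyl ether of 23 at the side-chain hydroxyl | CC[C@@H](OCc1ccccc1)[C@H]1CCC[C@H]2[C@H]3[C@H](C)[C@H](O)[C@@]4(OC(=O)C(C)=C4OC)[C@]3(O)CCCN12 | intermediate
23 | CNP0267781.1 | CC[C@@H](O)[C@H]1CCC[C@H]2[C@H]3[C@H](C)[C@H](O)[C@@]4(OC(=O)C(C)=C4OC)[C@]3(O)CCCN12 | target

Total step count: 13. Longest linear sequence: 12 steps (steps 1–3 and 5–13; step 4 is a one-step side branch).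

Steps most likely to fail

Step 6. The radical stage may be lost to back electron transfer, to protodesilylation that leaves an N-methyl amine, or to oligomerisation of the acrylate; the conjugate addition may also stop at a kinetic mixture of ring isomers. The fallback sets out from 13, isolated after the dark stage. Anodic oxidation in MeOH (Et4NOTs, carbon electrodes) should exchange silicon for methoxy and give the N-(methoxymethyl)piperidine F1. Me3SiOTf in CH2Cl2 at −78 °C ionises it to the N-methylene iminium ion, which is captured by the zinc homoenolate prop-2-en-1-yl 3-(iodozincio)propanoate F2 (from prop-2-en-1-yl 3-iodopropanoate and zinc dust in THF). This Mannich-type addition forms the same CH2–CH2 bond by two-electron chemistry and returns to the route at 14.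

Step 11. The tetronate anion may enolise the ketone instead of adding, may add to the wrong carbonyl face, the alkoxide may undergo retro-aldol cleavage before the second deprotonation, or the ring closure may proceed without the lithium bridge and give the other spiro configuration. The fallback sets out from 17 and separates the events. Me3SiCHN2 in MeOH/toluene gives the methyl ester F3. Lithiated 19 at −78 °C followed by Et3SiOTf gives the triethylsilyl ether F4, in which retro-aldol is blocked. KN(SiMe3)2 (2.5 equiv) in THF from −78 to 0 °C, then DBU to equilibrate the methyl-bearing centre, should effect a Dieckmann-type closure to the silylated spiro ketone F5; here the silyloxy group turns away from the methoxy substituent of the furanolate and steers the closure. HF·pyridine removes the silyl group and returns to the route at 21.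

Step 5. Cross metathesis may stall on the hindered 1,1-disubstituted olefin, lose material to homodimerisation of 7, or suffer migration of the exocyclic double bond into the lactone ring. The fallback sets out from 7. Boc2O (neat, 60 °C) gives the carbamate F6 and ozonolysis (O3, CH2Cl2, −78 °C; PPh3) the aldehyde F7. Horner–Wadsworth–Emmons olefination with the lithium salt of the phosphonate F8 (from 8, LiN(iPr)2 and ClP(O)(OEt)2 through enol phosphate to phosphonate rearrangement) gives the N-Boc alkylidene lactone F9. TsOH·H2O in MeCN at 50 °C removes the Boc group and returns to the route at 11.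

Further compounds
F1 | step 6 | (3R,4S)-3-[(2S,6R)-6-[(1R)-1-(benzyloxy)propyl]-1-(methoxymethyl)piperidin-2-yl]-4-methyloxolan-2-one | CC[C@@H](OCc1ccccc1)[C@H]1CCC[C@@H]([C@H]2[C@H](C)COC2=O)N1COC
F2 | step 6 | prop-2-en-1-yl 3-(iodozincio)propanoate | C=CCOC(=O)CC[Zn]I
F3 | step 11 | methyl (2S)-2-[(4R,10R,10aS)-4-[(1R)-1-(benzyloxy)propyl]-9-oxoperhydropyrido[1,2-a]azepin-10-yl]propanoate | CC[C@@H](OCc1ccccc1)[C@H]1CCC[C@H]2[C@@H]([C@H](C)C(=O)OC)C(=O)CCCN12
F4 | step 11 | triethylsilyl ether of the ketone adduct of F3 with 19 (butenolide C5 epimers) | CC[C@@H](OCc1ccccc1)[C@H]1CCC[C@H]2[C@@H]([C@H](C)C(=O)OC)[C@](O[Si](CC)(CC)CC)(C3OC(=O)C(C)=C3OC)CCCN12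
F5 | step 11 | triethylsilyl ether of 21 at the tertiary hydroxyl | CC[C@@H](OCc1ccccc1)[C@H]1CCC[C@H]2[C@H]3[C@H](C)C(=O)[C@@]4(OC(=O)C(C)=C4OC)[C@]3(O[Si](CC)(CC)CC)CCCN12
F6 | step 5 | tert-butyl N-[(3R,4R)-3-(benzyloxy)non-8-en-4-yl]-N-[(trimethylsilyl)methyl]carbamate | CC[C@@H](OCc1ccccc1)[C@H](N(C[Si](C)(C)C)C(=O)OC(C)(C)C)CCCC=C
F7 | step 5 | tert-butyl N-[(3R,4R)-3-(benzyloxy)-8-oxooctan-4-yl]-N-[(trimethylsilyl)methyl]carbamate | CC[C@@H](OCc1ccccc1)[C@H](N(C[Si](C)(C)C)C(=O)OC(C)(C)C)CCCC=O
F8 | step 5 | diethyl [(4R)-4-methyl-2-oxooxolan-3-yl]phosphonate (C3 epimers) | CCOP(=O)(OCC)C1[C@H](C)COC1=O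
F9 | step 5 | tert-butyl N-[(3R,4R)-3-(benzyloxy)-8-[(4S)-4-methyl-2-oxooxolan-3-ylidene]octan-4-yl]-N-[(trimethylsilyl)methyl]carbamate (E drawn) | CC[C@@H](OCc1ccccc1)[C@H](N(C[Si](C)(C)C)C(=O)OC(C)(C)C)CCC/C=C1\[C@H](C)COC1=O
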